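Remark on numbering: the chain is counted C1 to C7 with the free hydroxyl on C3 and the acetate on C5. Substitutive names give the ester carbon the locant 3, so names and chain count run in opposite directions; both carbinol centres are S in either count.

## Structural features

The target is an acyclic 1,7-diarylheptane: a chain C1–C7 with no ring in it, carrying a 4-hydroxy-3-methoxyphenyl ring at each end. Oxygen sits on C3 (free secondary alcohol) and on C5 (secondary acetate). The two stereocentres are separated only by the C4 methylene, both are S, and they stand 1,3-anti. Apart from the acetyl group the molecule is C2-symmetric, so a 1,3-acetyl shift would regenerate the same compound, but diol and diacetate are different substances and the acylation level must be controlled. The fragile elements are the secondary acetate (lost or shifted by hydroxide, fluoride or strong acid), the β-hydroxy ketone stage on the way to it (dehydration, retro-aldol) and the two electron-rich, acidic phenols, which therefore travel as benzyl ethers. The real difficulty is not the carbon skeleton but the anti-1,3-dioxygen pattern in one absolute sense together with exactly one acetyl group. The key step exploits three facts: C4–C5–C6 with its lone oxygen on C5 has the carbon–oxygen pattern of epichlorohydrin; C3 has to pass through the carbonyl oxidation level anyway and can be made nucleophilic as a 1,3-dithiane carbon; and C7 is benzylic and available as a benzylmagnesium reagent.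

## Logic of the disconnections

**17 to 16.** The two phenolic O–H bonds are exchanged for O–CH2Ph bonds. Free phenols would quench the alkyllithium and Grignard steps and would be oxidised during thioacetal cleavage, and one of the purchased materials already carries this ether. Nothing is gained in skeleton, but every earlier step becomes possible with a single kind of protecting group. The forward step must be neutral so that the secondary ester is neither cleaved nor lost, and it must come after all sulfur has left the molecule.

**16 to 15.** Two bonds are cut together: the acyl–O5 bond and the C3–H bond. Both arise in one redox esterification, so 16 goes back to a compound with a ketone at C3 and a free hydroxyl at C5. One stereocentre and the whole mono-acylation problem disappear. The forward step has to deliver hydride to C3 from a species tethered to O5, so that the anti relation results, and it must not trigger retro-aldol or dehydration of 15.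

**15 to 14.** The C3 carbonyl is exchanged for the two C–S bonds of a six-membered thioacetal. No skeletal bond changes, but C3 becomes a carbon that can carry negative charge while its oxidation level is kept. The demand is an unmasking that spares the aldol unit and the alkoxyarenes.

**14 to 5, 10 and 9.** C3–C4 and C6–C7 are cut. They flank the three-carbon unit C4–C5–C6, whose only functional group is the C5 oxygen; in 10 both flanking carbons are electrophilic and C5 is already a stereocentre of known configuration. 14 falls into three pieces, two of them achiral and of similar size, and the stereocentre is bought. The forward step must make two nucleophiles react in a fixed order at fixed carbons: first the carbanion from 5 at the ring CH2 of 10, then 9 at the carbon that carried chlorine. The opposite regiochemistry in the first event would give the mirror image.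

**5 to 3 and 4, then 2 and 1.** The two C–S bonds go back to an aldehyde and a dithiol, the aldehyde to a primary alcohol, and the O–benzyl bond to a phenol. 1 already contains the ring and C1–C3; only the oxidation level of C3 and the phenol protection are missing. The forward steps require phenol-selective alkylation, an oxidation that stops at the aldehyde, and a thioacetalisation that leaves the aryl benzyl ether alone.

**9 to 8, 7 and 6.** The C–Mg bond goes back to C–Cl, this to C–OH, and the CH2OH group to the formyl group of 6, which already carries the protected phenol. The one real demand is magnesium insertion into an electron-rich benzylic chloride without homocoupling.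

## Other disconnections considered

**Alternative 1:** Ring-opening cross-metathesis.
- **Cut:** C1=C2 and C6=C7 of the bis-styrene A1, (1E,3R,5R,6E)-5-hydroxy-1,7-bis(4-hydroxy-3-methoxyphenyl)hepta-1,6-dien-3-yl acetate. A1 is the target with two extra double bonds; its R,R descriptors denote the same spatial arrangement as S,S in the target, because a vinyl neighbour outranks the C4 methylene.
- **Forward key step:** the trans-configured cyclopentene A2, (1R,4R)-4-hydroxycyclopent-2-en-1-yl acetate, would be opened by a ruthenium alkylidene (second-generation Hoveyda–Grubbs catalyst) and capped at both ends by the styrene A3, 2-methoxy-4-vinylphenol. Hydrogenation of A1 would then give the target.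
- **In its favour:** the ring of A2 already holds C3, C4 and C5 with both stereocentres, the anti relation and the single acetate. Ruthenium carbenes tolerate free phenols, so no protecting group is needed, and only two steps follow A2. On step economy and protecting-group economy this plan is better than the chosen one.
- **Against it here:** a cyclopentene has little ring strain, and one flanked by two allylic oxygen substituents is a reluctant substrate. Ring opening is therefore reversible and competes with self-metathesis and polymerisation of the electron-rich A3. A2 belongs to the trans series, whereas enzymatic desymmetrisation supplies the cis series, so one carbinol carbon would first have to be inverted. In A1 both C–O bonds are allylic and conjugated with para-hydroxyphenyl groups, so ionisation (racemisation, allylic transposition) and hydrogenolysis during alkene reduction are real threats.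
- **Comparison:** the two plans are equal in drawing chirality from a small enantiopure building block. The chosen plan forms its bonds by irreversible polar substitutions at unhindered CH2 carbons, while A1 would arise from an equilibrium-controlled carbene process; the price for that security is roughly twice the step count.

**Alternative 2:** Two-directional carbonyl allylation from the alcohol oxidation level.
- **Cut:** C2–C3 and C5–C6. C3–C4–C5 is traced to A5, propane-1,3-diol, and each arm to A6, allyl acetate. The product of the key step is A4, (4S,6S)-nona-1,8-diene-4,6-diol, whose S,S centres have the arrangement of the target.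
- **Forward key step:** a cyclometalated iridium C,O-benzoate complex is assembled from [Ir(cod)Cl]2, a chiral bisphosphine, a nitrobenzoic acid and Cs2CO3. It dehydrogenates each primary alcohol of A5 to the aldehyde and allylates it with the allyliridium species formed from A6.
- **In its favour:** both stereocentres are created in one catalytic step from very cheap achiral feedstocks. Double addition to a symmetric substrate should give high enantiopurity, since the minor sense of addition is diverted into the meso diastereomer. No chiral-pool material and no preformed allylmetal reagent are needed. In stereocentre construction this plan is better than the chosen one.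
- **Against it here:** A4 has nine chain carbons. Each allyl arm brings C2, C1 and one terminal carbon that the target does not contain, so simple arylation of the vinyl groups would put three carbons, not two, between ring and carbinol. Each terminal CH2 would have to be excised by oxidative cleavage after diol protection, the aryl ring added to the resulting carbonyl carbon, and the new benzylic oxygen removed. The diol would then still need mono-acetylation with control of the acylation level.
- **Comparison:** the skeleton match is poorer, and the overall sequence is expected to be no shorter than ten steps. The chosen plan receives C3 at the carbonyl level, so reduction and mono-acetylation merge into one step and no carbon is discarded.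

**Alternative 3:** Double B-alkyl Suzuki–Miyaura coupling.
- **Cut:** the aryl–C1 and C7–aryl bonds.
- **Forward key step:** A8, (4R,6R)-4,6-diethenyl-2,2-dimethyl-1,3-dioxane, would be hydroborated at both vinyl groups with 9-BBN. (R,R in A8 is the S,S arrangement of the target, because the vinyl groups change the priorities.) The two primary alkylboranes would be coupled with A9, 1-(benzyloxy)-4-bromo-2-methoxybenzene, under Pd(dppf)Cl2 and aqueous base to give A7, (4S,6S)-4,6-bis{2-[4-(benzyloxy)-3-methoxyphenyl]ethyl}-2,2-dimethyl-1,3-dioxane.
- **In its favour:** each vinyl group becomes exactly the CH2–CH2 link, so the chain length is right. Both rings arrive late in one flask, and C2 symmetry makes the two ends react alike. The coupling tolerates ethers and acetals and needs no cryogenic organolithium chemistry; in operational robustness of the key step this plan is better.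
- **Against it here:** A8 is not a catalogue compound and needs its own enantioselective synthesis of several steps, in which both stereocentres must be made. The electron-rich A9 adds slowly to zerovalent palladium. After A7 the diol must be released and mono-acetylated in separate operations.
- **Comparison:** the plans are equal in convergence, since each joins three components and forms two C–C bonds in one flask. They are also equal in the number of steps after the key step (three each). The chosen plan is shorter overall because its chiral component is purchased, and it places the acetate through the mechanism of the reduction and not through a separate acylation.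

Key step: step 7

## Route

Step 1
Reactants: 1 dihydroconiferyl alcohol [4-(3-hydroxypropyl)-2-methoxyphenol]
Product: 2 3-[4-(benzyloxy)-3-methoxyphenyl]propan-1-ol
Conditions: BnBr (1.05 equiv), K2CO3, acetone, reflux
Reagents that add atoms: benzyl bromide, BrCc1ccccc1
Why: Williamson ether synthesis; carbonate deprotonates only the phenol, so the phenoxide is benzylated by SN2 while the far less acidic primary alcohol stays free.

Step 2
Reactants: 2 3-[4-(benzyloxy)-3-methoxyphenyl]propan-1-ol
Product: 3 3-[4-(benzyloxy)-3-methoxyphenyl]propanal
Conditions: TEMPO (0.1 equiv), PhI(OAc)2 (1.1 equiv), CH2Cl2, rt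
Reagents that add atoms: none
Why: TEMPO-catalysed alcohol oxidation through the oxoammonium ion, with PhI(OAc)2 as terminal oxidant, should stop at the aldehyde in the absence of water; the near-neutral medium spares the benzyl ether and limits self-aldol of the enolisable aldehyde, which is used promptly.

Step 3
Reactants: 3 3-[4-(benzyloxy)-3-methoxyphenyl]propanal; 4 propane-1,3-dithiol
Product: 5 2-{2-[4-(benzyloxy)-3-methoxyphenyl]ethyl}-1,3-dithiane
Conditions: BF3·OEt2 (0.2 equiv), CH2Cl2, −10 to 0 °C
Reagents that add atoms: none
Why: Lewis-acid-catalysed thioacetalisation, driven by formation of the six-membered dithiane and loss of water; a substoichiometric amount of BF3·OEt2 at low temperature should not cleave the aryl benzyl ether.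

Step 4
Reactants: 6 4-(benzyloxy)-3-methoxybenzaldehyde (O-benzylvanillin)
Product: 7 [4-(benzyloxy)-3-methoxyphenyl]methanol
Conditions: NaBH4, MeOH, 0 °C
Reagents that add atoms: none
Why: Borohydride reduction of an aromatic aldehyde to the benzylic alcohol; the ethers are inert.

Step 5
Reactants: 7 [4-(benzyloxy)-3-methoxyphenyl]methanol
Product: 8 1-(benzyloxy)-4-(chloromethyl)-2-methoxybenzene
Conditions: SOCl2 (1.2 equiv), CH2Cl2, 0 °C to rt; volatiles removed, used crude
Reagents that add atoms: thionyl chloride, O=S(Cl)Cl
Why: Chlorodehydroxylation through the chlorosulfite, made easy by the electron-rich ring; the ionisable chloride is not chromatographed but freed of volatiles and used at once.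

Step 6
Reactants: 8 1-(benzyloxy)-4-(chloromethyl)-2-methoxybenzene
Product: 9 4-(benzyloxy)-3-methoxybenzylmagnesium chloride (titrated solution, used the same day)
Conditions: Mg turnings (3 equiv, I2-activated), 2-MeTHF, 0 °C, slow addition
Reagents that add atoms: magnesium, [Mg]
Why: Grignard formation by magnesium insertion into the benzylic C–Cl bond; the chloride in place of the bromide, excess metal, low temperature, dilution and slow addition are chosen to hold down Wurtz homocoupling, and the aryl ethers are inert to the reagent.

Step 7
Reactants: 5 2-{2-[4-(benzyloxy)-3-methoxyphenyl]ethyl}-1,3-dithiane; 10 (R)-epichlorohydrin [(2R)-2-(chloromethyl)oxirane]; 9 4-(benzyloxy)-3-methoxybenzylmagnesium chloride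
Product: 14 (2S)-4-[4-(benzyloxy)-3-methoxyphenyl]-1-(2-{2-[4-(benzyloxy)-3-methoxyphenyl]ethyl}-1,3-dithian-2-yl)butan-2-ol, via 2-lithio-1,3-dithiane 11 (not isolated), via chlorohydrin lithium alkoxide 12 (not isolated), via terminal epoxide 13 (not isolated)
Conditions: 5, n-BuLi (1.05 equiv), THF, −30 °C, 2 h; then 10 (1.0 equiv), −78 to 0 °C; then CuI (0.2 equiv), 9 (1.6 equiv), −40 to 0 °C; aq. NH4Cl
Reagents that add atoms: none
Why: n-BuLi removes the thioacetal C–H of 5 and gives the sulfur-stabilised carbanion 11, in which C3 has the reverse of its carbonyl polarity. At −78 °C 11 opens the oxirane of 10 by SN2 attack at the ring CH2 (C4) to alkoxide 12, and on warming the alkoxide displaces chloride in a 3-exo-tet closure to the new oxirane 13; this transient three-membered ring is the only ring formed and it is reopened, so no ring persists. Grignard reagent 9, converted by catalytic CuI into a benzylcopper species, opens 13 by SN2 at its terminal CH2 (C6), which forms C6–C7, and aqueous NH4Cl releases 14. The closest known reaction type is the use of epichlorohydrin as a bis-electrophilic linchpin between a lithiated 1,3-dithiane and a second carbon nucleophile, joined to the copper-catalysed Grignard opening of monosubstituted epoxides. No stereocentre is created: C5 is never a reaction site, both substitutions occur at its CH2 neighbours, and the descriptor changes from R in 10, 12 and 13 to S in 14 only because the priorities of the two arms change. The first selectivity needed is attack of 11 at the epoxide carbon and not at C–Cl, which would lead to the enantiomer; ring strain and the reluctance of the bulky, soft 2-alkyl-2-lithiodithiane to displace a primary chloride at −78 °C secure it. The second is single addition of 11, secured by the temperature gap: 12 does not close until the mixture is warmed, by which time 11 has been consumed, so 13 never meets the dithiane anion. The third is opening of 13 at the unsubstituted carbon by carbon and not by halide, secured by sterics and by copper catalysis at or below 0 °C.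

Step 8
Reactants: 14 (2S)-4-[4-(benzyloxy)-3-methoxyphenyl]-1-(2-{2-[4-(benzyloxy)-3-methoxyphenyl]ethyl}-1,3-dithian-2-yl)butan-2-ol
Product: 15 (5S)-1,7-bis[4-(benzyloxy)-3-methoxyphenyl]-5-hydroxyheptan-3-one
Conditions: I2 (3 equiv), NaHCO3, MeCN/H2O (4:1), 0 °C; aq. Na2S2O3
Reagents that add atoms: water, O
Why: Oxidative thioacetal hydrolysis: iodine turns sulfur into a leaving group, water adds to the thionium carbon, and bicarbonate buffers the hydrogen iodide so that the β-hydroxy ketone should neither dehydrate nor undergo retro-aldol cleavage. Iodine without a stronger activator is not expected to iodinate the alkoxyarenes at 0 °C, and the C5 centre is not involved.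

Step 9
Reactants: 15 (5S)-1,7-bis[4-(benzyloxy)-3-methoxyphenyl]-5-hydroxyheptan-3-one
Product: 16 (3S,5S)-1,7-bis[4-(benzyloxy)-3-methoxyphenyl]-5-hydroxyheptan-3-yl acetate
Conditions: MeCHO (6 equiv, freshly distilled), SmI2 (0.2 equiv), THF, −10 °C
Reagents that add atoms: acetaldehyde, CC=O
Why: Evans–Tishchenko reaction: divalent samarium is oxidised by the aldehyde to a trivalent samarium alkoxide, which holds the C5 oxygen as its acetaldehyde hemiacetal together with the C3 carbonyl. Hydride shifts from the hemiacetal carbon to C3 within a chair-like six-membered transition state, which sets C3 anti to C5 (S at chain C3) and leaves the acetyl group on O5; this mechanism produces neither free diol nor diacetate.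

Step 10
Reactants: 16 (3S,5S)-1,7-bis[4-(benzyloxy)-3-methoxyphenyl]-5-hydroxyheptan-3-yl acetate
Product: 17 (3S,5S)-5-hydroxy-1,7-bis(4-hydroxy-3-methoxyphenyl)heptan-3-yl acetate
Conditions: H2 (1 atm), 10% Pd/C, EtOAc, rt
Reagents that add atoms: none
Why: Hydrogenolysis of the two aryl benzyl ethers on palladium under neutral conditions; the secondary acetate, the secondary alcohol and the oxygen-free benzylic CH2 groups should not be touched. Any acetyl shift between O3 and O5 would be degenerate because the two chain ends are identical.

## Compound list

1 | dihydroconiferyl alcohol [4-(3-hydroxypropyl)-2-methoxyphenol] | COc1cc(CCCO)ccc1O | starting material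
2 | 3-[4-(benzyloxy)-3-methoxyphenyl]propan-1-ol | COc1cc(CCCO)ccc1OCc1ccccc1 | intermediate
3 | 3-[4-(benzyloxy)-3-methoxyphenyl]propanal | COc1cc(CCC=O)ccc1OCc1ccccc1 | intermediate
4 | propane-1,3-dithiol | SCCCS | starting material
5 | 2-{2-[4-(benzyloxy)-3-methoxyphenyl]ethyl}-1,3-dithiane | COc1cc(CCC2SCCCS2)ccc1OCc1ccccc1 | intermediate
6 | 4-(benzyloxy)-3-methoxybenzaldehyde (O-benzylvanillin) | COc1cc(C=O)ccc1OCc1ccccc1 | starting material
7 | [4-(benzyloxy)-3-methoxyphenyl]methanol | COc1cc(CO)ccc1OCc1ccccc1 | intermediate
8 | 1-(benzyloxy)-4-(chloromethyl)-2-methoxybenzene | COc1cc(CCl)ccc1OCc1ccccc1 | intermediate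
9 | 4-(benzyloxy)-3-methoxybenzylmagnesium chloride | COc1cc(C[Mg]Cl)ccc1OCc1ccccc1 | intermediate
10 | (R)-epichlorohydrin [(2R)-2-(chloromethyl)oxirane] | ClC[C@H]1CO1 | starting material
11 | 2-{2-[4-(benzyloxy)-3-methoxyphenyl]ethyl}-2-lithio-1,3-dithiane (formed in the flask of step 7) | COc1cc(CCC2([Li])SCCCS2)ccc1OCc1ccccc1 | intermediate
12 | lithium (2R)-1-chloro-3-(2-{2-[4-(benzyloxy)-3-methoxyphenyl]ethyl}-1,3-dithian-2-yl)propan-2-olate (formed in the flask of step 7) | COc1cc(CCC2(C[C@@H](O[Li])CCl)SCCCS2)ccc1OCc1ccccc1 | intermediate
13 | (2R)-2-[(2-{2-[4-(benzyloxy)-3-methoxyphenyl]ethyl}-1,3-dithian-2-yl)methyl]oxirane (formed in the flask of step 7) | COc1cc(CCC2(C[C@@H]3CO3)SCCCS2)ccc1OCc1ccccc1 | intermediate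
14 | (2S)-4-[4-(benzyloxy)-3-methoxyphenyl]-1-(2-{2-[4-(benzyloxy)-3-methoxyphenyl]ethyl}-1,3-dithian-2-yl)butan-2-ol | COc1cc(CCC2(C[C@@H](O)CCc3ccc(OCc4ccccc4)c(OC)c3)SCCCS2)ccc1OCc1ccccc1 | intermediate
15 | (5S)-1,7-bis[4-(benzyloxy)-3-methoxyphenyl]-5-hydroxyheptan-3-one | COc1cc(CCC(=O)C[C@@H](O)CCc2ccc(OCc3ccccc3)c(OC)c2)ccc1OCc1ccccc1 | intermediate
16 | (3S,5S)-1,7-bis[4-(benzyloxy)-3-methoxyphenyl]-5-hydroxyheptan-3-yl acetate | COc1cc(CC[C@H](O)C[C@H](CCc2ccc(OCc3ccccc3)c(OC)c2)OC(C)=O)ccc1OCc1ccccc1 | intermediate
17 | (3S,5S)-5-hydroxy-1,7-bis(4-hydroxy-3-methoxyphenyl)heptan-3-yl acetate | COc1cc(CC[C@H](O)C[C@H](CCc2ccc(O)c(OC)c2)OC(C)=O)ccc1O | target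

## Step count and least certain steps

Total: 10 steps, in two parallel three-step branches (steps 1–3 and 4–6) followed by steps 7–10. Longest linear sequence: 7 steps (1, 2, 3, 7, 8, 9, 10).

**Step 7 (key step).** The most likely failure is loss of control over the order of events in one flask.
- A second dithiane anion may add to the newly closed epoxide if closure begins before the anion is spent.
- Halide may open the epoxide in place of carbon once magnesium halide is present.
- 5 may be partly metalated at the benzylic ether CH2, because 2-alkyl dithianes are deprotonated slowly.

Fallback, setting out from 9 and returning at 14: the two bonds are made in separate flasks and in the opposite order, which requires the mirror-image linchpin. Grignard reagent 9 opens (S)-epichlorohydrin (ClC[C@@H]1CO1) at the ring CH2 under CuI catalysis at −40 °C and gives (2S)-4-[4-(benzyloxy)-3-methoxyphenyl]-1-chlorobutan-2-ol F1. Aqueous NaOH closes it to (2S)-2-{2-[4-(benzyloxy)-3-methoxyphenyl]ethyl}oxirane F2, which is purified. The lithio derivative of 5 (that is, 11) then opens F2 at its CH2 carbon in THF between −30 and 0 °C and gives 14 with the same S configuration.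

**Step 6.** The most likely failure is Wurtz-type homocoupling during magnesium insertion, together with decomposition of the ionisable chloride before insertion; both are typical of para-alkoxybenzyl halides.

Fallback, setting out from 8 and from epoxide 13 (isolated by working up step 7 after the ring closure) and returning at 14: the benzylic carbanion is stabilised by a sulfonyl group in place of magnesium. 8 and PhSO2Na in DMF give 1-(benzyloxy)-2-methoxy-4-[(phenylsulfonyl)methyl]benzene F3. Its lithio derivative (n-BuLi, THF, −78 °C, then warming) opens 13 at the terminal carbon to (2S)-4-(benzenesulfonyl)-4-[4-(benzyloxy)-3-methoxyphenyl]-1-(2-{2-[4-(benzyloxy)-3-methoxyphenyl]ethyl}-1,3-dithian-2-yl)butan-2-ol F4, as both epimers at the sulfonyl-bearing carbon. Reductive desulfonylation with Mg in MeOH removes the sulfonyl group and gives 14.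

**Step 8.** The most likely failure is electrophilic attack of the halogen on the two electron-rich rings, or dehydration of the aldol while sulfur is being removed.

Fallback, setting out from 3 and returning at 15: the C4–C5 bond is made by an aldol addition, so that C3 arrives as a ketone and no thioacetal has to be cleaved. Commercial zingerone is benzylated (BnBr, K2CO3) to 4-[4-(benzyloxy)-3-methoxyphenyl]butan-2-one F5. LDA and TMSCl at −78 °C convert F5 into the terminal silyl enol ether ({4-[4-(benzyloxy)-3-methoxyphenyl]but-1-en-2-yl}oxy)trimethylsilane F6. An enantioselective Mukaiyama aldol addition of F6 to aldehyde 3, followed by acidic desilylation, gives 15. The catalyst would be a chiral oxazaborolidinone Lewis acid (the B-butyl oxazaborolidinone of N-tosyltryptophan, enantiomer chosen for the 5S product) in EtCN at −78 °C. Enantiomeric purity then rests on the catalyst and not on the chiral pool; it would have to be checked and, if necessary, raised by crystallisation before step 9.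

**Step 9.** The most likely failure is stalling of the catalytic cycle or retro-aldol cleavage of 15 on the Lewis acid. Traces of sulfur or iodine from step 8 can consume the divalent samarium, and acetaldehyde can be lost to self-condensation.

Fallback, setting out from 15 and returning at 16: reduction and acylation are separated. Hydroxyl-directed reduction with Me4NBH(OAc)3 in MeCN/AcOH at −30 °C (Evans–Saksena reduction, internal hydride delivery, anti) gives (3S,5S)-1,7-bis[4-(benzyloxy)-3-methoxyphenyl]heptane-3,5-diol F7. MeC(OMe)3 with catalytic pyridinium p-toluenesulfonate converts F7 into the cyclic orthoacetate (4S,6S)-4,6-bis{2-[4-(benzyloxy)-3-methoxyphenyl]ethyl}-2-methoxy-2-methyl-1,3-dioxane F8. Mild aqueous acid opens F8 to exactly one acetate, 16. Because F7 is C2-symmetric, either ring oxygen may keep the acetyl group and the same compound results.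

## Further compounds

F1 | step 7 | (2S)-4-[4-(benzyloxy)-3-methoxyphenyl]-1-chlorobutan-2-ol | ClC[C@@H](O)CCc1ccc(OCc2ccccc2)c(OC)c1
F2 | step 7 | (2S)-2-{2-[4-(benzyloxy)-3-methoxyphenyl]ethyl}oxirane | C1O[C@H]1CCc2ccc(OCc3ccccc3)c(OC)c2
F3 | step 6 | 1-(benzyloxy)-2-methoxy-4-[(phenylsulfonyl)methyl]benzene | COc1cc(CS(=O)(=O)c2ccccc2)ccc1OCc1ccccc1
F4 | step 6 | (2S)-4-(benzenesulfonyl)-4-[4-(benzyloxy)-3-methoxyphenyl]-1-(2-{2-[4-(benzyloxy)-3-methoxyphenyl]ethyl}-1,3-dithian-2-yl)butan-2-ol (both epimers at the sulfonyl-bearing carbon) | COc1cc(CCC2(C[C@@H](O)CC(c3ccc(OCc4ccccc4)c(OC)c3)S(=O)(=O)c3ccccc3)SCCCS2)ccc1OCc1ccccc1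
F5 | step 8 | 4-[4-(benzyloxy)-3-methoxyphenyl]butan-2-one | COc1cc(CCC(C)=O)ccc1OCc1ccccc1
F6 | step 8 | ({4-[4-(benzyloxy)-3-methoxyphenyl]but-1-en-2-yl}oxy)trimethylsilane | COc1cc(CCC(=C)O[Si](C)(C)C)ccc1OCc1ccccc1
F7 | step 9 | (3S,5S)-1,7-bis[4-(benzyloxy)-3-methoxyphenyl]heptane-3,5-diol | COc1cc(CC[C@H](O)C[C@@H](O)CCc2ccc(OCc3ccccc3)c(OC)c2)ccc1OCc1ccccc1
F8 | step 9 | (4S,6S)-4,6-bis{2-[4-(benzyloxy)-3-methoxyphenyl]ethyl}-2-methoxy-2-methyl-1,3-dioxane | COc1cc(CC[C@H]2C[C@H](CCc3ccc(OCc4ccccc4)c(OC)c3)OC(C)(OC)O2)ccc1OCc1ccccc1
A1 | alternative 1 | (1E,3R,5R,6E)-5-hydroxy-1,7-bis(4-hydroxy-3-methoxyphenyl)hepta-1,6-dien-3-yl acetate | COc1cc(/C=C/[C@H](O)C[C@H](/C=C/c2ccc(O)c(OC)c2)OC(C)=O)ccc1O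
A2 | alternative 1 | (1R,4R)-4-hydroxycyclopent-2-en-1-yl acetate | C1=C[C@H](O)C[C@H]1OC(C)=O
A3 | alternative 1 | 2-methoxy-4-vinylphenol | COc1cc(C=C)ccc1O
A4 | alternative 2 | (4S,6S)-nona-1,8-diene-4,6-diol | C=CC[C@H](O)C[C@@H](O)CC=C
A5 | alternative 2 | propane-1,3-diol | OCCCO
A6 | alternative 2 | allyl acetate (prop-2-en-1-yl acetate) | C=CCOC(C)=O
A7 | alternative 3 | (4S,6S)-4,6-bis{2-[4-(benzyloxy)-3-methoxyphenyl]ethyl}-2,2-dimethyl-1,3-dioxane | COc1cc(CC[C@H]2C[C@H](CCc3ccc(OCc4ccccc4)c(OC)c3)OC(C)(C)O2)ccc1OCc1ccccc1
A8 | alternative 3 | (4R,6R)-4,6-diethenyl-2,2-dimethyl-1,3-dioxane | C=C[C@H]1C[C@H](C=C)OC(C)(C)O1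
A9 | alternative 3 | 1-(benzyloxy)-4-bromo-2-methoxybenzene | COc1cc(Br)ccc1OCc1ccccc1
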